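**Strategy.** The route rests on disconnecting the bond between C2 of the γ-pyrone (ring C) and C1' of the catechol ring B, the biaryl-type bond that completes the seven-membered oxepine (ring D). The key step exploits the acidic C2–H of ring C (next to O1, β to the C4 carbonyl) and the C3–CH2–C(=CMe2)–O–C2' bridge, which holds an ortho C1'–Br over C2. A palladium-catalysed intramolecular direct arylation closes ring D and creates the flavone C2–aryl bond in one operation. The precursor is a fully decorated 2-unsubstituted 3-alkylchromone, assembled convergently from an o-hydroxyaryl enaminone and a 2-aryloxyallyl bromide.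

Key step: step 15

Remark: the target is achiral. The only stereochemical elements on the way are the E double bond of enaminone 8 and the racemic stereocentre of phosphonate 14; both disappear in the following step.

**Ring A branch**

Step 1
Reactants: 1 2,4,6-trihydroxyacetophenone
Product: 2 1-[2,6-dihydroxy-4-(2-methylbut-3-yn-2-yloxy)phenyl]ethanone
Conditions: K2CO3 (1.1 equiv), KI, CuI (cat.), acetone, reflux
Reagents that add atoms: 3-chloro-3-methylbut-1-yne C#CC(C)(C)Cl
Why: The para hydroxyl is the only non-chelated and the most acidic OH of 1, so a copper-assisted Williamson-type O-alkylation with the tertiary propargylic chloride should stop at the mono 4-O-ether and leave the two hydrogen-bonded ortho hydroxyls free.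

Step 2
Reactants: 2 1-[2,6-dihydroxy-4-(2-methylbut-3-yn-2-yloxy)phenyl]ethanone
Product: 3 1-[2-hydroxy-4-(2-methylbut-3-yn-2-yloxy)-6-(triisopropylsilyloxy)phenyl]ethanone
Conditions: i-Pr3SiCl (1.05 equiv), imidazole, DMF, 0 °C to rt
Reagents that add atoms: triisopropylsilyl chloride CC(C)[Si](Cl)(C(C)C)C(C)C
Why: The two ortho hydroxyls of 2 are equivalent and, after the first silyl ether formation, the remaining one is locked in the hydrogen bond to the acetyl group, so mono-silylation should tag exactly one ortho oxygen.

Step 3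
Reactants: 3 1-[2-hydroxy-4-(2-methylbut-3-yn-2-yloxy)-6-(triisopropylsilyloxy)phenyl]ethanone
Product: 5 1-[5-hydroxy-2,2-dimethyl-7-(triisopropylsilyloxy)-2H-chromen-6-yl]ethanone, via allenylphenol 4 (not isolated)
Conditions: o-xylene, 140 °C
Reagents that add atoms: none
Why: This is the aromatic propargyl Claisen rearrangement followed by 1,5-hydrogen shift and 6π-oxa-electrocyclisation (standard chromene synthesis); the chelate between the carbonyl and the free OH fixes the ring double bond so that the shift should go to the carbon next to the free OH (also the one not shielded by the silyl ether), and the non-chelated 4-OH closes the pyran.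

Step 4
Reactants: 5 1-[5-hydroxy-2,2-dimethyl-7-(triisopropylsilyloxy)-2H-chromen-6-yl]ethanone
Product: 6 1-[5-hydroxy-8-iodo-2,2-dimethyl-7-(triisopropylsilyloxy)-2H-chromen-6-yl]ethanone
Conditions: N-iodosuccinimide (1.05 equiv), CH2Cl2, 0 °C
Reagents that add atoms: N-iodosuccinimide O=C1CCC(=O)N1I
Why: Electrophilic aromatic iodination should occur at C8, the only free ring position, which is para to the free phenol and flanked by two ether oxygens and therefore far more reactive than the chromene double bond.

Step 5
Reactants: 6 1-[5-hydroxy-8-iodo-2,2-dimethyl-7-(triisopropylsilyloxy)-2H-chromen-6-yl]ethanone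
Product: 7 1-[5-hydroxy-2,2-dimethyl-8-(3-methylbut-2-enyl)-7-(triisopropylsilyloxy)-2H-chromen-6-yl]ethanone
Conditions: Bu3Sn(CH2CH=CMe2), Pd(PPh3)4 (5 mol %), DMF, 90 °C
Reagents that add atoms: tributyl(3-methylbut-2-enyl)stannane CCCC[Sn](CCCC)(CCCC)CC=C(C)C
Why: A Stille cross-coupling under neutral conditions (sparing the silyl ether and the free phenol) should place the linear prenyl group next to the silylated oxygen, reductive elimination occurring at the unsubstituted allyl terminus.

Step 6
Reactants: 7 1-[5-hydroxy-2,2-dimethyl-8-(3-methylbut-2-enyl)-7-(triisopropylsilyloxy)-2H-chromen-6-yl]ethanone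
Product: 8 (E)-3-(dimethylamino)-1-[5-hydroxy-2,2-dimethyl-8-(3-methylbut-2-enyl)-7-(triisopropylsilyloxy)-2H-chromen-6-yl]prop-2-en-1-one
Conditions: Me2NCH(OMe)2 (3 equiv), toluene, 85 °C
Reagents that add atoms: N,N-dimethylformamide dimethyl acetal COC(OC)N(C)C
Why: Condensation of the methyl ketone with the amide acetal (enaminone formation, first stage of the enaminone chromone synthesis) should give the E enaminone, the chelated phenol being inert to the reagent at this temperature.

**Ring B branch**

Step 7
Reactants: 9 3,4-dihydroxybenzaldehyde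
Product: 10 3,4-bis(tert-butyldimethylsilyloxy)benzaldehyde
Conditions: t-BuMe2SiCl (2.3 equiv), imidazole, DMF, rt
Reagents that add atoms: tert-butyldimethylsilyl chloride CC(C)(C)[Si](C)(C)Cl
Why: Standard bis-silyl ether protection masks the catechol with groups that tolerate hydride, ylide and palladium chemistry and leave at the end under fluoride.

Step 8
Reactants: 10 3,4-bis(tert-butyldimethylsilyloxy)benzaldehyde
Product: 12 3,4-bis(tert-butyldimethylsilyloxy)phenol, via aryl formate 11 (not isolated)
Conditions: mCPBA, CH2Cl2, 0 °C to rt; then Et3N (cat.), MeOH, 0 °C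
Reagents that add atoms: 3-chloroperoxybenzoic acid OOC(=O)c1cccc(Cl)c1
Why: In this Baeyer–Villiger (Dakin-type) oxidation the electron-rich aryl group migrates in the Criegee intermediate, and the labile aryl formate is methanolysed under amine catalysis mild enough to keep the aryl silyl ethers.

Step 9
Reactants: 12 3,4-bis(tert-butyldimethylsilyloxy)phenol
Product: 13 2-bromo-4,5-bis(tert-butyldimethylsilyloxy)phenol
Conditions: N-bromosuccinimide (1.0 equiv), MeCN, −20 °C
Reagents that add atoms: N-bromosuccinimide O=C1CCC(=O)N1Br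
Why: Electrophilic aromatic bromination should go ortho to the free OH and para to the 3-silyloxy group, the other ortho position being wedged between two oxygens.

Step 10
Reactants: 13 2-bromo-4,5-bis(tert-butyldimethylsilyloxy)phenol
Product: 14 ethyl 2-[2-bromo-4,5-bis(tert-butyldimethylsilyloxy)phenoxy]-2-(diethoxyphosphoryl)acetate (racemic)
Conditions: N2=C(CO2Et)P(O)(OEt)2, Rh2(OAc)4 (1 mol %), toluene, 80 °C
Reagents that add atoms: triethyl diazophosphonoacetate CCOC(=O)C(=[N+]=[N-])P(=O)(OCC)OCC
Why: Rhodium-carbenoid O–H insertion into the phenol forms the aryl ether under neutral conditions that spare the silyl ethers; the new stereocentre is formed racemic and is destroyed in the next step.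

Step 11
Reactants: 14 ethyl 2-[2-bromo-4,5-bis(tert-butyldimethylsilyloxy)phenoxy]-2-(diethoxyphosphoryl)acetate
Product: 15 ethyl 2-[2-bromo-4,5-bis(tert-butyldimethylsilyloxy)phenoxy]-3-methylbut-2-enoate
Conditions: NaH, THF, 0 °C; acetone (excess), rt to 50 °C
Reagents that add atoms: acetone CC(C)=O
Why: A Horner–Wadsworth–Emmons olefination of acetone with the α-aryloxy phosphonoacetate should install the tetrasubstituted aryl enol ether, with no E/Z question because both new alkene substituents are methyl.

Step 12
Reactants: 15 ethyl 2-[2-bromo-4,5-bis(tert-butyldimethylsilyloxy)phenoxy]-3-methylbut-2-enoate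
Product: 16 2-[2-bromo-4,5-bis(tert-butyldimethylsilyloxy)phenoxy]-3-methylbut-2-en-1-ol
Conditions: i-Bu2AlH (2.5 equiv), CH2Cl2, −78 to 0 °C; aqueous potassium sodium tartrate
Reagents that add atoms: none
Why: 1,2-Reduction of the enoate with the aluminium hydride should give the allylic alcohol without touching the aryl bromide, the silyl ethers or the enol ether, and the work-up is non-acidic.

Step 13
Reactants: 16 2-[2-bromo-4,5-bis(tert-butyldimethylsilyloxy)phenoxy]-3-methylbut-2-en-1-ol
Product: 17 1-bromo-2-[(1-bromo-3-methylbut-2-en-2-yl)oxy]-4,5-bis(tert-butyldimethylsilyloxy)benzene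
Conditions: CBr4, PPh3, CH2Cl2, 0 °C; filtered through Et3N-deactivated silica and used at once
Reagents that add atoms: tetrabromomethane BrC(Br)(Br)Br
Why: The Appel reaction converts the primary allylic alcohol into the bromide under neutral conditions, avoiding the acid that would hydrolyse the enol ether.

**Union, key step and deprotection**

Step 14
Reactants: 8 (E)-3-(dimethylamino)-1-[5-hydroxy-2,2-dimethyl-8-(3-methylbut-2-enyl)-7-(triisopropylsilyloxy)-2H-chromen-6-yl]prop-2-en-1-one; 17 1-bromo-2-[(1-bromo-3-methylbut-2-en-2-yl)oxy]-4,5-bis(tert-butyldimethylsilyloxy)benzene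
Product: 18 3-{2-[2-bromo-4,5-bis(tert-butyldimethylsilyloxy)phenoxy]-3-methylbut-2-enyl}-8,8-dimethyl-6-(3-methylbut-2-enyl)-5-(triisopropylsilyloxy)-4H,8H-pyrano[2,3-f]chromen-4-one
Conditions: NaHCO3 (2 equiv), NaI (cat.), DMF, 60 °C
Reagents that add atoms: none
Why: In this domino C-alkylation/annulation of an o-hydroxyaryl enaminone the nucleophilic α-carbon attacks the primary allylic carbon (SN2), the iminium formed is trapped by the only free phenolic OH and dimethylamine is eliminated to give the 3-substituted chromone; because the other ortho oxygen is silylated, only the angular pyranochromone with the silyloxy group next to the prenyl group can form.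

Step 15
Reactants: 18 3-{2-[2-bromo-4,5-bis(tert-butyldimethylsilyloxy)phenoxy]-3-methylbut-2-enyl}-8,8-dimethyl-6-(3-methylbut-2-enyl)-5-(triisopropylsilyloxy)-4H,8H-pyrano[2,3-f]chromen-4-one
Product: 19 5-O-triisopropylsilyl-4',5'-bis-O-(tert-butyldimethylsilyl)isocycloheterophyllin
Conditions: Pd(OAc)2 (10 mol %), PCy3·HBF4 (20 mol %), PivOH (30 mol %), K2CO3 (2.5 equiv), toluene, 110 °C
Reagents that add atoms: none
Why: Zerovalent palladium (formed from Pd(OAc)2 and PCy3) inserts into the electron-rich C1'–Br bond, the C3–CH2–C(=CMe2)–O–C2' tether holds the arylpalladium over C2 of ring C, pivalate-assisted concerted metalation–deprotonation of the acidic C2–H gives an eight-membered palladacycle, and reductive elimination forms the C2–C1' bond. The closest known reaction type is the intramolecular palladium-catalysed direct C–H arylation of heteroarenes by tethered aryl halides, established for five- to seven-membered rings and for C2 of chromones. Ring D (the oxepine) is closed in a formal 7-endo mode with respect to the C2=C3 bond; a Heck-type 7-endo carbopalladation followed by enolate-mediated β-hydride elimination would give the same product, because aryl transfer to the β-carbon of the enone is the electronically preferred sense. No stereocentre is created. The step needs selectivity for the sp2 C2–H over the doubly allylic CH2 of the bridge (sp3 arylation would give a dihydrobenzofuran) and over protodebromination; this is secured by the much higher kinetic acidity of C2–H, by C3 being fully substituted so that C2 is the only ring C position available, and by bromine being the only halogen and sitting ortho to the bridge oxygen. Carbonate in a non-polar solvent is chosen so that the three aryl silyl ethers and the acid-labile enol ether should survive.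

Step 16
Reactants: 19 5-O-triisopropylsilyl-4',5'-bis-O-(tert-butyldimethylsilyl)isocycloheterophyllin
Product: 20 isocycloheterophyllin
Conditions: Bu4NF (3.5 equiv), AcOH (3.5 equiv), THF, 0 °C
Reagents that add atoms: none
Why: Fluoride-mediated cleavage of all three aryl silyl ethers, buffered with acetic acid so that the catechol is not exposed to base nor the enol ether to strong acid, should release the target in one global deprotection.

**Compound list**

1 | 2,4,6-trihydroxyacetophenone | CC(=O)c1c(O)cc(O)cc1O | starting material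
2 | 1-[2,6-dihydroxy-4-(2-methylbut-3-yn-2-yloxy)phenyl]ethanone | CC(=O)c1c(O)cc(OC(C)(C)C#C)cc1O | intermediate
3 | 1-[2-hydroxy-4-(2-methylbut-3-yn-2-yloxy)-6-(triisopropylsilyloxy)phenyl]ethanone | CC(=O)c1c(O)cc(OC(C)(C)C#C)cc1O[Si](C(C)C)(C(C)C)C(C)C | intermediate
4 | 1-[2,4-dihydroxy-3-(3-methylbuta-1,2-dienyl)-6-(triisopropylsilyloxy)phenyl]ethanone (allenylphenol, not isolated) | CC(=O)c1c(O)c(C=C=C(C)C)c(O)cc1O[Si](C(C)C)(C(C)C)C(C)C | intermediate
5 | 1-[5-hydroxy-2,2-dimethyl-7-(triisopropylsilyloxy)-2H-chromen-6-yl]ethanone | CC(=O)c1c(O)c2C=CC(C)(C)Oc2cc1O[Si](C(C)C)(C(C)C)C(C)C | intermediate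
6 | 1-[5-hydroxy-8-iodo-2,2-dimethyl-7-(triisopropylsilyloxy)-2H-chromen-6-yl]ethanone | CC(=O)c1c(O)c2C=CC(C)(C)Oc2c(I)c1O[Si](C(C)C)(C(C)C)C(C)C | intermediate
7 | 1-[5-hydroxy-2,2-dimethyl-8-(3-methylbut-2-enyl)-7-(triisopropylsilyloxy)-2H-chromen-6-yl]ethanone | CC(=O)c1c(O)c2C=CC(C)(C)Oc2c(CC=C(C)C)c1O[Si](C(C)C)(C(C)C)C(C)C | intermediate
8 | (E)-3-(dimethylamino)-1-[5-hydroxy-2,2-dimethyl-8-(3-methylbut-2-enyl)-7-(triisopropylsilyloxy)-2H-chromen-6-yl]prop-2-en-1-one | CN(C)/C=C/C(=O)c1c(O)c2C=CC(C)(C)Oc2c(CC=C(C)C)c1O[Si](C(C)C)(C(C)C)C(C)C | intermediate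
9 | 3,4-dihydroxybenzaldehyde | O=Cc1ccc(O)c(O)c1 | starting material
10 | 3,4-bis(tert-butyldimethylsilyloxy)benzaldehyde | O=Cc1ccc(O[Si](C)(C)C(C)(C)C)c(O[Si](C)(C)C(C)(C)C)c1 | intermediate
11 | 3,4-bis(tert-butyldimethylsilyloxy)phenyl formate (not isolated) | O=COc1ccc(O[Si](C)(C)C(C)(C)C)c(O[Si](C)(C)C(C)(C)C)c1 | intermediate
12 | 3,4-bis(tert-butyldimethylsilyloxy)phenol | Oc1ccc(O[Si](C)(C)C(C)(C)C)c(O[Si](C)(C)C(C)(C)C)c1 | intermediate
13 | 2-bromo-4,5-bis(tert-butyldimethylsilyloxy)phenol | Oc1cc(O[Si](C)(C)C(C)(C)C)c(O[Si](C)(C)C(C)(C)C)cc1Br | intermediate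
14 | ethyl 2-[2-bromo-4,5-bis(tert-butyldimethylsilyloxy)phenoxy]-2-(diethoxyphosphoryl)acetate (racemic) | CCOC(=O)C(Oc1cc(O[Si](C)(C)C(C)(C)C)c(O[Si](C)(C)C(C)(C)C)cc1Br)P(=O)(OCC)OCC | intermediate
15 | ethyl 2-[2-bromo-4,5-bis(tert-butyldimethylsilyloxy)phenoxy]-3-methylbut-2-enoate | CCOC(=O)C(Oc1cc(O[Si](C)(C)C(C)(C)C)c(O[Si](C)(C)C(C)(C)C)cc1Br)=C(C)C | intermediate
16 | 2-[2-bromo-4,5-bis(tert-butyldimethylsilyloxy)phenoxy]-3-methylbut-2-en-1-ol | OCC(Oc1cc(O[Si](C)(C)C(C)(C)C)c(O[Si](C)(C)C(C)(C)C)cc1Br)=C(C)C | intermediate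
17 | 1-bromo-2-[(1-bromo-3-methylbut-2-en-2-yl)oxy]-4,5-bis(tert-butyldimethylsilyloxy)benzene | BrCC(Oc1cc(O[Si](C)(C)C(C)(C)C)c(O[Si](C)(C)C(C)(C)C)cc1Br)=C(C)C | intermediate
18 | 3-{2-[2-bromo-4,5-bis(tert-butyldimethylsilyloxy)phenoxy]-3-methylbut-2-enyl}-8,8-dimethyl-6-(3-methylbut-2-enyl)-5-(triisopropylsilyloxy)-4H,8H-pyrano[2,3-f]chromen-4-one (2-unsubstituted chromone, angular 7,8-fused dimethylpyran) | CC(C)=CCc1c2c(c3occ(CC(Oc4cc(O[Si](C)(C)C(C)(C)C)c(O[Si](C)(C)C(C)(C)C)cc4Br)=C(C)C)c(=O)c3c1O[Si](C(C)C)(C(C)C)C(C)C)C=CC(C)(C)O2 | intermediate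
19 | 5-O-triisopropylsilyl-4',5'-bis-O-(tert-butyldimethylsilyl)isocycloheterophyllin | CC(C)=CCc1c2c(c3oc4c(c(=O)c3c1O[Si](C(C)C)(C(C)C)C(C)C)CC(=C(C)C)Oc1cc(O[Si](C)(C)C(C)(C)C)c(O[Si](C)(C)C(C)(C)C)cc1-4)C=CC(C)(C)O2 | intermediate
20 | isocycloheterophyllin | CC(C)=CCc1c2c(c3oc4c(c(=O)c3c1O)CC(=C(C)C)Oc1cc(O)c(O)cc1-4)C=CC(C)(C)O2 | target

**Step count and risks**

Total step count: 16. Longest linear sequence: 10 steps (steps 7 to 13, then 14, 15 and 16).

Steps most likely to fail:

Step 15. Arylation of the bridge CH2 through a six-membered palladacycle, or protodebromination, may outrun closure of the seven-membered ring, and the base at 110 °C may strip silyl groups. The fallback sets out from 18 and comes back at 19. Deprotonative zincation of the only ring C C–H of 18 with TMPZnCl·LiCl in THF at 25 °C would give the 2-chlorozincio chromone F1. Addition of Pd(OAc)2 and SPhos at 50 °C would then close ring D by an intramolecular Negishi coupling with the C1'–Br bond. This replaces the carboxylate-assisted C–H cleavage at palladium by a stoichiometric low-temperature metalation and forms the same bond.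

Step 3. The propargyl Claisen shift may go to the carbon next to the silyl ether, or the pyran may close through the chelated hydroxyl, eroding the regiochemical tag on which the chromone annulation depends. The fallback sets out from 2 and comes back at 5. The symmetrical ether 2 would be heated in o-xylene at 140 °C, where only one chromene can arise, to give 1-(5,7-dihydroxy-2,2-dimethyl-2H-chromen-6-yl)ethanone F2. Silylation with i-Pr3SiCl and imidazole at −20 °C should then favour the 7-hydroxyl, which is flanked by C8–H, over the peri-hindered 5-hydroxyl. Regiocontrol thus comes from steric differentiation after ring formation instead of from the chelation-directed rearrangement.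

Step 14. O-alkylation, ionisation of the allylic bromide with attack at the tertiary terminus, or loss of the silyl group before ring closure may divert the domino sequence. The fallback sets out from 7 (with 17) and comes back at 18. The dianion of 7, made with LiN(SiMe3)2 (2.2 equiv) in THF at −78 °C, would be C-alkylated with 17 to give the chain-extended ketone 1-[5-hydroxy-2,2-dimethyl-8-(3-methylbut-2-enyl)-7-(triisopropylsilyloxy)-2H-chromen-6-yl]-4-[2-bromo-4,5-bis(tert-butyldimethylsilyloxy)phenoxy]-5-methylhex-4-en-1-one F3. Heating F3 with Me2NCH(OMe)2 in toluene at 100 °C would form the enaminone at the α-methylene, which cyclises through the only free hydroxyl with loss of dimethylamine to give 18.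

**Further compounds**

F1 | step 15 | 2-chlorozincio derivative of chromone 18 | CC(C)=CCc1c2c(c3oc([Zn]Cl)c(CC(Oc4cc(O[Si](C)(C)C(C)(C)C)c(O[Si](C)(C)C(C)(C)C)cc4Br)=C(C)C)c(=O)c3c1O[Si](C(C)C)(C(C)C)C(C)C)C=CC(C)(C)O2
F2 | step 3 | 1-(5,7-dihydroxy-2,2-dimethyl-2H-chromen-6-yl)ethanone | CC(=O)c1c(O)cc2OC(C)(C)C=Cc2c1O
F3 | step 14 | 1-[5-hydroxy-2,2-dimethyl-8-(3-methylbut-2-enyl)-7-(triisopropylsilyloxy)-2H-chromen-6-yl]-4-[2-bromo-4,5-bis(tert-butyldimethylsilyloxy)phenoxy]-5-methylhex-4-en-1-one | O=C(CCC(Oc1cc(O[Si](C)(C)C(C)(C)C)c(O[Si](C)(C)C(C)(C)C)cc1Br)=C(C)C)c1c(O)c2C=CC(C)(C)Oc2c(CC=C(C)C)c1O[Si](C(C)C)(C(C)C)C(C)C
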